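I want to know which flask ends with more target after the same time: Wednesday's at 20 °C or Thursday's at −5 °C.

- Wednesday's: substrate 0.29 M; gas 26 mM (held); temperature 20 °C; time 5.0 min
- Thursday's: substrate 0.29 M; gas 26 mM (held); temperature −5 °C; time 5.0 min

    substrate + coupling partner ⇌ isomer of the product (K1 = 120 L mol⁻¹, k1 = 4.1 L mol⁻¹ min⁻¹, Ea1 = 56.0 kJ mol⁻¹, ΔH1 = 8.00 kJ mol⁻¹)
    2 substrate → self-condensation product (k2 = 0.29 L mol⁻¹ min⁻¹, Ea2 = 47.0 kJ mol⁻¹)
    gas ⇌ coupling partner, rate k3*(csat - [coupling partner]) (k3 = 62 min⁻¹, csat = 26 mM)
    substrate + coupling partner ⇌ target (K4 = 44 L mol⁻¹, k4 = 11 L mol⁻¹ min⁻¹, Ea4 = 59.0 kJ mol⁻¹, ΔH4 = 43.0 kJ mol⁻¹)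
    (constants at 20 °C)

- percentages count the substrate that a species holds: one self-condensation product counts as two
- a step written with two of one species runs at k times the square of its concentration and takes two of it each time
- at the start none of coupling partner is dissolved
- at 20 °C the constants are as listed, elsewhere as the activation energies and enthalpies make them

1. the flask that comes out highest in amount of target, in percent of the substrate charged, or "all alike" when all lie within 1.5 percentage points (Wednesday's / Thursday's / all alike)
2. target at the end, in percent of the substrate charged, Wednesday's
3. target at the end, in percent of the substrate charged, Thursday's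

The gas refills the coupling partner at 62 min⁻¹, far faster than the substrate can use it, at about 4.38 min⁻¹, so I hold c(coupling partner) at 26 mM. That makes the two steps of the substrate with the coupling partner pseudo-first-order, while the self-condensation stays second-order in substrate.

One thing looks wrong at once: at 20 °C the target forms 2.68 times faster than the isomer of the product, yet the isomer is bound 2.73 times tighter. Both hold because an equilibrium constant is forward over back: target comes undone at 0.250 min⁻¹, the isomer at 0.0342 min⁻¹. Target is the quick product of kinetic control, and its climb has a stop.

I carry that stop. On Wednesday it is 1.14: the holding ratio, the c(target)/c(substrate) at which the step to target stands still, its equilibrium constant times c(coupling partner). The step's undoing over its making equals the actual ratio over the holding ratio. On Thursday the constant is 8.49 L mol⁻¹, so the holding ratio is 0.221.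

As a share of target plus substrate, these give 53.4% and 18.1%. The step relaxes with a half-life of 1.29 min on Wednesday, well inside 5.0 min, and 4.19 min on Thursday. So I expect Thursday's flask near 10.2%, and Wednesday's higher but under 53.4%, since two other products draw on the same substrate.

The forecast says Wednesday's, with 31.5% and 8.8%, on the ground that at the low temperature “the reaction is about ten times slower and remains kinetically limited”. My Thursday figure stands a little above its number.

Wednesday's flask comes out highest, with 31.8% against 9.15%, as the forecast said. At 5.00 min Wednesday's flask has a target-to-substrate ratio of 1.23, above its holding ratio of 1.14, so undoing runs at 1.08 times making. At the same time Thursday's flask has a ratio of 0.122, below its holding ratio of 0.221, so undoing runs at 0.551 times making.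

The rate constants are assumed; the flask was simulated.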